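**Assumption:** (R)-(−)-linalool, (S)-(+)-linalool (coriander-derived, high ee) and L-homoserine are bought as single enantiomers.

## Retrosynthetic overview

1. The bond between ring carbon C2 of the oxabicycle and the first CH2 of the vinyl-carbinol side chain is cut last: a photochemical radical cross-coupling joins bicyclic alcohol 13 to lactol 15 from (S)-linalool, which carries the tertiary carbinol.
2. The quaternary ring carbon C3 comes from a bicyclic β-keto ester: alkylation with iodide 9, decarboxylation, then exo-methylation (electrophiles enter exo, so methyl last puts the long chain endo).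
3. Iodide 9 (C–Br stereocentre, CMe2Cl) comes from L-homoserine.
4. The carbocycle is closed by a Dieckmann reaction of oxolane diester 4, made from (R)-linalool.
5. Ring order: oxolane first (oxa-Michael), then the 7-oxabicyclo[2.2.1]heptane (Dieckmann C–C closure).

## Route

**Step 1**
Reactants: 1, (R)-(−)-linalool
Product: 2, (5R)-5-ethenyl-5-methyloxolan-2-ol (lactol, anomer mixture)
Conditions: O3 (1.0 equiv, Sudan III endpoint), CH2Cl2/MeOH, −78 °C; Me2S
Reagents that add atoms: ozone, [O-][O+]=O
Why: Chemoselective ozonolysis of the electron-rich trisubstituted alkene over the vinyl group; the aldehyde closes onto the tertiary OH, and the bought carbinol centre is untouched.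

**Step 2**
Reactants: 2
Product: 3, tert-butyl 2-[(5R)-5-ethenyl-5-methyloxolan-2-yl]acetate (cis/trans mixture at C2)
Conditions: Ph3P=CHCO2tBu, toluene, 80 °C; then KOtBu (10 mol%), THF, 0 °C
Reagents that add atoms: tert-butyl (triphenylphosphoranylidene)acetate, CC(C)(C)OC(=O)C=P(c1ccccc1)(c1ccccc1)c1ccccc1
Why: Wittig olefination of the lactol followed by 5-exo oxa-Michael addition of the tertiary alkoxide; the C2 configuration is not yet controlled and is corrected in step 8.

**Step 3**
Reactants: 3
Product: 4, methyl (2R)-5-(2-tert-butoxy-2-oxoethyl)-2-methyloxolane-2-carboxylate (cis/trans mixture)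
Conditions: O3, 2.5 M NaOH in MeOH, CH2Cl2, −78 °C
Reagents that add atoms: ozone, [O-][O+]=O; methanol, CO
Why: Ozonolysis in basic methanol converts the vinyl group directly to the methyl ester (the aldehyde hemiacetal is oxidised in situ); the quaternary centre cannot epimerise and the tert-butyl ester is inert at −78 °C.

**Step 4**
Reactants: 5, L-homoserine
Product: 6, (S)-3-bromodihydrofuran-2(3H)-one
Conditions: NaNO2, KBr, 2.5 M H2SO4, 0 °C to rt; extract; TsOH (cat.), toluene
Reagents that add atoms: potassium bromide, [K+].[Br-]
Why: Diazotisation with carboxylate participation (α-lactone, double inversion) gives the α-bromo acid with retention, which lactonises; this buys the C–Br stereocentre.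

**Step 5**
Reactants: 6
Product: 7, (S)-3-bromo-4-methylpentane-1,4-diol
Conditions: MeMgBr (3.2 equiv), CeCl3, THF, −78 °C; AcOH quench at −78 °C
Reagents that add atoms: methylmagnesium bromide, C[Mg]Br
Why: Double organocerium addition to the lactone carbonyl builds the CMe2OH group; low basicity and a cold quench avoid enolisation of the C–Br centre and epoxide closure.

**Step 6**
Reactants: 7
Product: 8, (S)-3-bromo-5-iodo-2-methylpentan-2-ol
Conditions: I2, PPh3, imidazole, CH2Cl2, 0 °C
Reagents that add atoms: iodine, II
Why: Appel iodination is selective for the primary alcohol over the hindered tertiary one; the stereocentre is not involved.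

**Step 7**
Reactants: 8
Product: 9, (S)-3-bromo-4-chloro-1-iodo-4-methylpentane
Conditions: conc. HCl, CaCl2, CH2Cl2 (two-phase), 0 °C to rt
Reagents that add atoms: hydrogen chloride, Cl
Why: SN1 substitution of the tertiary alcohol through a bromine-bridged cation; chloride opens at the tertiary carbon, so the C–Br configuration is retained.

**Step 8**
Reactants: 4; 9
Product: 10, tert-butyl (1S,4R)-2-[(3S)-3-bromo-4-chloro-4-methylpentyl]-4-methyl-3-oxo-7-oxabicyclo[2.2.1]heptane-2-carboxylate (C2 configuration inconsequential)
Conditions: KOtBu (1.05 equiv), THF, 0 °C to rt; then 9 (1.2 equiv), DMF, 40 °C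
Reagents that add atoms: none
Why: Dieckmann condensation of the acetate enolate onto the methyl ester closes the carbocycle. Only cis-4 can cyclise, and trans-4 equilibrates by reversible retro-oxa-Michael/oxa-Michael, so the second bridgehead is fixed by the bought quaternary centre. The stabilised enolate is then C-alkylated by the primary iodide in the same pot.

**Step 9**
Reactants: 10
Product: 11, (1R,4S)-3-[(3S)-3-bromo-4-chloro-4-methylpentyl]-1-methyl-7-oxabicyclo[2.2.1]heptan-2-one (C3 epimers)
Conditions: TFA, CH2Cl2, 0 °C to rt; then toluene, 70 °C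
Reagents that add atoms: none
Why: Acidolysis of the tert-butyl ester and decarboxylation of the β-keto acid; conditions are non-basic, so the bromochloride survives.

**Step 10**
Reactants: 11
Product: 12, (1R,3R,4S)-3-[(3S)-3-bromo-4-chloro-4-methylpentyl]-1,3-dimethyl-7-oxabicyclo[2.2.1]heptan-2-one (3-exo-methyl, 3-endo-alkyl)
Conditions: LiHMDS, THF, −78 °C; MeI, DMPU, −78 to −40 °C
Reagents that add atoms: iodomethane, CI
Why: Ketone enolate alkylation on the bicyclo[2.2.1] framework occurs from the exo face (syn to the oxygen bridge), so methyl enters exo and pushes the side chain endo, setting the quaternary centre. The enolate is kept cold to avoid β-alkoxide ring opening.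

**Step 11**
Reactants: 12
Product: 13, (1R,3S,4S)-3-[(3S)-3-bromo-4-chloro-4-methylpentyl]-1,3-dimethyl-7-oxabicyclo[2.2.1]heptan-2-ol (mainly 2-endo-OH)
Conditions: DIBAL-H, CH2Cl2, −78 to 0 °C
Reagents that add atoms: none
Why: Hydride reduction of the hindered ketone (exo delivery); the carbinol configuration is irrelevant because it becomes a radical in step 13.

**Step 12**
Reactants: 14, (S)-(+)-linalool
Product: 15, (5S)-5-ethenyl-5-methyloxolan-2-ol (lactol, anomer mixture)
Conditions: O3 (1.0 equiv, Sudan III endpoint), CH2Cl2/MeOH, −78 °C; Me2S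
Reagents that add atoms: ozone, [O-][O+]=O
Why: Same selective ozonolysis as step 1 on the other enantiomer; this buys the side-chain carbinol centre.

**Step 13**
Reactants: 13; 15 (2.5 equiv)
Product: 16, (3S)-5-[(1R,2S,3S,4S)-3-((3S)-3-bromo-4-chloro-4-methylpentyl)-1,3-dimethyl-7-oxabicyclo[2.2.1]heptan-2-yl]-3-methylpent-1-en-3-yl formate
Conditions: 13, N-aryl benzoxazolium salt, pyridine, MTBE, rt; then 15 pre-mixed with MesI(OAc)2, [Ir(dF(CF3)ppy)2(dtbbpy)]PF6 (2 mol%), Ni(acac)2/KTp* (10 mol%), MTBE/DMSO, 450 nm LEDs, rt
Reagents that add atoms: none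
Why: Proposed new method: the excited Ir catalyst oxidises the NHC adduct of 13 to the secondary bicyclic radical, and the reduced catalyst reduces the lactol–iodine(III) adduct of 15 to an anomeric alkoxy radical whose β-scission releases the primary radical •CH2CH2C(Me)(OCHO)CH=CH2 (the lactol carbon becomes the O-formate). Ni(II) captures only the unhindered primary radical, and the hindered ring radical attacks the Ni–CH2 carbon (SH2) on its exo face, away from the ethano bridge and the endo chain, giving chain exo and H endo. The closest known reactions are NHC-alcohol/carboxylic acid radical-sorting sp3–sp3 coupling and iodine(III)-mediated alkoxy-radical fragmentation of lactols to formates.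

**Step 14**
Reactants: 16
Product: 17, target
Conditions: KHCO3, MeOH, 0 °C to rt
Reagents that add atoms: none
Why: Mild methanolysis of the tertiary formate; no stereocentre is touched, and the conditions are too mild to eliminate the bromochloride.

## Compound list

1 | (R)-(−)-linalool | C=C[C@](C)(O)CCC=C(C)C | starting material
2 | (5R)-5-ethenyl-5-methyloxolan-2-ol | C=C[C@@]1(C)CCC(O)O1 | intermediate
3 | tert-butyl 2-[(5R)-5-ethenyl-5-methyloxolan-2-yl]acetate | C=C[C@@]1(C)CCC(CC(=O)OC(C)(C)C)O1 | intermediate
4 | methyl (2R)-5-(2-tert-butoxy-2-oxoethyl)-2-methyloxolane-2-carboxylate | COC(=O)[C@@]1(C)CCC(CC(=O)OC(C)(C)C)O1 | intermediate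
5 | L-homoserine | N[C@@H](CCO)C(=O)O | starting material
6 | (S)-3-bromodihydrofuran-2(3H)-one | Br[C@H]1CCOC1=O | intermediate
7 | (S)-3-bromo-4-methylpentane-1,4-diol | OCC[C@H](Br)C(C)(C)O | intermediate
8 | (S)-3-bromo-5-iodo-2-methylpentan-2-ol | ICC[C@H](Br)C(C)(C)O | intermediate
9 | (S)-3-bromo-4-chloro-1-iodo-4-methylpentane | ICC[C@H](Br)C(C)(C)Cl | intermediate
10 | tert-butyl (1S,4R)-2-[(3S)-3-bromo-4-chloro-4-methylpentyl]-4-methyl-3-oxo-7-oxabicyclo[2.2.1]heptane-2-carboxylate | O=C1C(CC[C@H](Br)C(C)(C)Cl)(C(=O)OC(C)(C)C)[C@@H]2CC[C@@]1(C)O2 | intermediate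
11 | (1R,4S)-3-[(3S)-3-bromo-4-chloro-4-methylpentyl]-1-methyl-7-oxabicyclo[2.2.1]heptan-2-one | O=C1C(CC[C@H](Br)C(C)(C)Cl)[C@@H]2CC[C@@]1(C)O2 | intermediate
12 | (1R,3R,4S)-3-[(3S)-3-bromo-4-chloro-4-methylpentyl]-1,3-dimethyl-7-oxabicyclo[2.2.1]heptan-2-one | O=C1[C@](C)(CC[C@H](Br)C(C)(C)Cl)[C@@H]2CC[C@@]1(C)O2 | intermediate
13 | (1R,3S,4S)-3-[(3S)-3-bromo-4-chloro-4-methylpentyl]-1,3-dimethyl-7-oxabicyclo[2.2.1]heptan-2-ol (2-endo-OH shown) | O[C@@H]1[C@](C)(CC[C@H](Br)C(C)(C)Cl)[C@@H]2CC[C@@]1(C)O2 | intermediate
14 | (S)-(+)-linalool | C=C[C@@](C)(O)CCC=C(C)C | starting material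
15 | (5S)-5-ethenyl-5-methyloxolan-2-ol | C=C[C@]1(C)CCC(O)O1 | intermediate
16 | O-formate of the target | C=C[C@@](C)(OC=O)CC[C@H]1[C@](C)(CC[C@H](Br)C(C)(C)Cl)[C@@H]2CC[C@@]1(C)O2 | intermediate
17 | (3S)-5-[(1R,2S,3S,4S)-3-((3S)-3-bromo-4-chloro-4-methylpentyl)-1,3-dimethyl-7-oxabicyclo[2.2.1]heptan-2-yl]-3-methylpent-1-en-3-ol | C=C[C@@](C)(O)CC[C@H]1[C@](C)(CC[C@H](Br)C(C)(C)Cl)[C@@H]2CC[C@@]1(C)O2 | target

## Step count and risks

Total steps: 14.

Longest linear sequence: 10 steps, from L-homoserine (steps 4, 5, 6, 7, 8, 9, 10, 11, 13, 14). The (R)-linalool branch is 9 steps to the target (steps 1, 2, 3, 8, 9, 10, 11, 13, 14) and the (S)-linalool branch is 3 (steps 12, 13, 14).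

Steps most likely to fail:

1. **Step 13 (proposed new coupling).** The lactol fragmentation may not mesh with the Ni radical-sorting cycle, and the ring radical is flanked by two fully substituted carbons, so activation of the alcohol and the SH2 step may both be slow. Fallback: make (S)-4-methyl-4-(triethylsilyloxy)hex-5-enoic acid from 14 (TESOTf; selective O3/PPh3; NaClO2) and couple it with 13 by the known NHC-alcohol/carboxylic acid radical-sorting cross-coupling, then remove TES with HF·pyridine.
2. **Step 8 (Dieckmann closure to the strained bicycle and in-pot alkylation).** Fallback: form the ketone by Rh(II)-carbenoid C–H insertion instead.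
   - (R)-Linalool is taken to (R)-2-ethenyl-2-methyloxolane (O3/NaBH4, then TsCl/NaH).
   - The vinyl group is oxidised to the acid (RuCl3/NaIO4) and converted to the diazoketone.
   - Rh2(OAc)4 1,5-insertion into the C–H next to the ring oxygen gives (1R,4S)-1-methyl-7-oxabicyclo[2.2.1]heptan-2-one.
   - This ketone is alkylated exo with 9 and then with MeI.
3. **Step 5 (organometallic addition to the α-bromo lactone; risk of racemisation or epoxide formation).** Fallback: install the carbinol before the bromide.
   - (R)-α-Hydroxy-γ-butyrolactone (from D-malic acid) with MeMgBr gives the triol.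
   - After pivaloylation of the primary OH, the secondary/tertiary diol is converted to its cyclic sulfate (SOCl2; RuCl3/NaIO4).
   - LiBr opens it at the secondary carbon with inversion to give the (S)-bromohydrin.
   - Pivalate removal and Appel iodination then give compound 8, which rejoins the route.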